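**Plan**

- Target numbering: C1(OBz)–C2=C3–C4(OBz)–C5(OH)–C6(OH)(C7H2OH); all four ring oxygens are cis, C7 lies on the other face.
- Retrosynthesis: the C4 benzoate and the C2=C3 alkene go back to a C4 ketone with a C2 carbinol (a 2-deoxyinosose); the C2–C3 bond is then cut, which unfolds the carbocycle into a methyl 6-deoxyhex-5-enopyranoside; last, the C6–C7 bond is cut to a pyranosid-3-ulose.
- Enabling feature: C1, C6 and C5 with their cis oxygens and the C7 branch are C2, C3 and C4 of a 3-C-(hydroxymethyl)-D-allopyranoside, and C4, C3 and C2 are its C5, C6 and C1. The exocyclic enol ether (latent C4 ketone enolate) and the anomeric carbon (latent C2 aldehyde) are therefore placed for a six-ring aldol.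
- Forward: methyl 4,6-O-benzylidene-α-D-glucopyranoside → 3-ulose → C7 added as a silylmethyl Grignard reagent and unmasked by Tamao oxidation → 2-benzoate, 3,4-acetonide, 5-ene → the single carbocycle closes by Ferrier carbocyclization while the pyranose opens → enone → reduction, benzoylation, acid.
- Stereochemistry: C1 and C5 are C2 and C4 of D-glucose, untouched; C6 comes from equatorial Grignard attack on the α-glycosid-3-ulose; C4 from hydride addition anti to the cis-fused dioxolane.

Key step: step 12

Remark: sugar numbering is used for the pyranosides and the target's ring numbering from the carbocyclization onward (sugar C2, C3, C4, C5, C6, C1 = ring C1, C6, C5, C4, C3, C2; branch carbon = C7). The C2 carbinol formed in the key step is expected as an epimer mixture and is carried on as such, because C2 becomes sp2 one step later.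

**Step 1**
Reactants: 1 methyl 4,6-O-benzylidene-α-D-glucopyranoside
Product: 3 methyl 4,6-O-benzylidene-2-O-(4-methoxybenzyl)-α-D-glucopyranoside, via stannylene acetal 2 (not isolated)
Conditions: Bu2SnO, toluene, reflux (−H2O); then 4-methoxybenzyl chloride, Bu4NI (cat.), toluene, 90 °C
Reagents that add atoms: 4-methoxybenzyl chloride, COc1ccc(CCl)cc1
Why: Stannylene-acetal-mediated regioselective O-alkylation: in the dibutylstannylene acetal of the trans-diequatorial 2,3-diol of an α-glucopyranoside the oxygen next to the axial anomeric methoxy group (O2) is the more nucleophilic one, so the PMB group should go mainly to O2 and leave only O3 free for oxidation.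

**Step 2**
Reactants: 3 methyl 4,6-O-benzylidene-2-O-(4-methoxybenzyl)-α-D-glucopyranoside
Product: 4 methyl 4,6-O-benzylidene-2-O-(4-methoxybenzyl)-α-D-ribo-hexopyranosid-3-ulose
Conditions: Dess–Martin periodinane, CH2Cl2, rt
Reagents that add atoms: none
Why: Dess–Martin oxidation of the single free secondary hydroxyl gives the 3-ulose under neutral, non-basic conditions, so the two α stereocenters (C2, C4) should not epimerise and the acetal and the PMB ether are untouched.

**Step 3**
Reactants: 4 methyl 4,6-O-benzylidene-2-O-(4-methoxybenzyl)-α-D-ribo-hexopyranosid-3-ulose; 5 (chloromethyl)(isopropoxy)dimethylsilane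
Product: 7 methyl 4,6-O-benzylidene-3-C-[(isopropoxydimethylsilyl)methyl]-2-O-(4-methoxybenzyl)-α-D-allopyranoside, via Grignard reagent 6 (not isolated)
Conditions: 5, Mg, THF, reflux; then 4, THF, 0 °C; aq NH4Cl
Reagents that add atoms: (chloromethyl)(isopropoxy)dimethylsilane (compound 5), CC(C)O[Si](C)(C)CCl
Why: Grignard addition to a ketone with a weakly basic silylmethyl reagent (a hydroxymethyl anion equivalent): the axial anomeric methoxy group blocks the axial (α-face) approach to C3, so the carbon nucleophile should enter equatorially and the new quaternary center carries an axial hydroxyl cis to O2 and O4 (D-allo), which is the configuration of C6 of the target.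

**Step 4**
Reactants: 7 methyl 4,6-O-benzylidene-3-C-[(isopropoxydimethylsilyl)methyl]-2-O-(4-methoxybenzyl)-α-D-allopyranoside
Product: 8 methyl 4,6-O-benzylidene-3-C-(hydroxymethyl)-2-O-(4-methoxybenzyl)-α-D-allopyranoside
Conditions: 30% H2O2, KF, KHCO3, THF/MeOH, rt
Reagents that add atoms: hydrogen peroxide, OO
Why: Tamao oxidation: fluoride-activated peroxide inserts oxygen into the C–Si bond of the alkoxysilane and turns the silylmethyl group into the C7 hydroxymethyl group, under mild conditions that leave acetal, PMB ether and glycoside intact and should outrun Peterson elimination of the β-hydroxysilane.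

**Step 5**
Reactants: 8 methyl 4,6-O-benzylidene-3-C-(hydroxymethyl)-2-O-(4-methoxybenzyl)-α-D-allopyranoside
Product: 9 methyl 4,6-O-benzylidene-3-C-[(tert-butyldimethylsilyloxy)methyl]-2-O-(4-methoxybenzyl)-α-D-allopyranoside
Conditions: TBSCl, imidazole, DMF, 0 °C to rt
Reagents that add atoms: tert-butyldimethylsilyl chloride, CC(C)(C)[Si](C)(C)Cl
Why: Silyl ether formation with TBSCl/imidazole is selective for the primary hydroxyl, because the neighbouring tertiary hydroxyl is far too hindered to be silylated under these conditions.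

**Step 6**
Reactants: 9 methyl 4,6-O-benzylidene-3-C-[(tert-butyldimethylsilyloxy)methyl]-2-O-(4-methoxybenzyl)-α-D-allopyranoside
Product: 10 methyl 4,6-O-benzylidene-3-C-[(tert-butyldimethylsilyloxy)methyl]-α-D-allopyranoside
Conditions: DDQ, CH2Cl2/pH 7 buffer, 0 °C to rt
Reagents that add atoms: none
Why: Oxidative PMB ether cleavage: DDQ abstracts hydride from the electron-rich benzylic position and water hydrolyses the oxocarbenium ion, freeing O2 while benzylidene acetal, TBS ether and glycoside are inert; the aqueous buffer should intercept the cation before the cis tertiary hydroxyl can trap it as an acetal.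

**Step 7**
Reactants: 10 methyl 4,6-O-benzylidene-3-C-[(tert-butyldimethylsilyloxy)methyl]-α-D-allopyranoside; 11 benzoyl chloride
Product: 12 methyl 2-O-benzoyl-4,6-O-benzylidene-3-C-[(tert-butyldimethylsilyloxy)methyl]-α-D-allopyranoside
Conditions: BzCl, pyridine, 4-(dimethylamino)pyridine (cat.), CH2Cl2, 0 °C to rt
Reagents that add atoms: benzoyl chloride (compound 11), O=C(Cl)c1ccccc1
Why: Acylation under pyridine/4-(dimethylamino)pyridine catalysis esterifies the only secondary hydroxyl, the tertiary C3 hydroxyl being unreactive, and installs the benzoate that ends on C1 of the target.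

**Step 8**
Reactants: 12 methyl 2-O-benzoyl-4,6-O-benzylidene-3-C-[(tert-butyldimethylsilyloxy)methyl]-α-D-allopyranoside
Product: 13 methyl 2-O-benzoyl-3-C-[(tert-butyldimethylsilyloxy)methyl]-α-D-allopyranoside
Conditions: H2 (1 atm), Pd(OH)2/C, EtOAc, rt
Reagents that add atoms: none
Why: Hydrogenolysis of the benzylidene acetal over Pd(OH)2/C in a neutral aprotic solvent releases O4 and O6 with loss of toluene, without touching the benzoate, the silyl ether or the methyl glycoside.

**Step 9**
Reactants: 13 methyl 2-O-benzoyl-3-C-[(tert-butyldimethylsilyloxy)methyl]-α-D-allopyranoside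
Product: 14 methyl 2-O-benzoyl-3-C-[(tert-butyldimethylsilyloxy)methyl]-6-deoxy-6-iodo-α-D-allopyranoside
Conditions: I2, PPh3, imidazole, toluene, 60 °C
Reagents that add atoms: iodine, [I][I]
Why: Appel-type (Garegg–Samuelsson) iodination: the alkoxyphosphonium ion is displaced by iodide in an SN2 reaction that is feasible only at the unhindered primary C6, so the secondary C4 and tertiary C3 hydroxyls should remain free.

**Step 10**
Reactants: 14 methyl 2-O-benzoyl-3-C-[(tert-butyldimethylsilyloxy)methyl]-6-deoxy-6-iodo-α-D-allopyranoside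
Product: 15 methyl 2-O-benzoyl-3-C-[(tert-butyldimethylsilyloxy)methyl]-6-deoxy-6-iodo-3,4-O-isopropylidene-α-D-allopyranoside
Conditions: 2-methoxypropene, pyridinium p-toluenesulfonate (cat.), CH2Cl2, 0 °C to rt
Reagents that add atoms: 2-methoxypropene, COC(C)=C
Why: Acid-catalysed ketalisation of the only diol left, the cis (axial/equatorial) O3/O4 pair, gives the cis-fused dioxolane, and the weak acid spares the silyl ether and the glycoside.

**Step 11**
Reactants: 15 methyl 2-O-benzoyl-3-C-[(tert-butyldimethylsilyloxy)methyl]-6-deoxy-6-iodo-3,4-O-isopropylidene-α-D-allopyranoside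
Product: 16 methyl 2-O-benzoyl-3-C-[(tert-butyldimethylsilyloxy)methyl]-6-deoxy-3,4-O-isopropylidene-α-D-ribo-hex-5-enopyranoside
Conditions: DBU, THF, reflux
Reagents that add atoms: none
Why: E2 dehydrohalogenation of the primary iodide by the non-nucleophilic amidine base removes H5, the only β-hydrogen, and gives the exocyclic enol ether, while benzoate and ketal are stable to DBU.

**Step 12**
Reactants: 16 methyl 2-O-benzoyl-3-C-[(tert-butyldimethylsilyloxy)methyl]-6-deoxy-3,4-O-isopropylidene-α-D-ribo-hex-5-enopyranoside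
Product: 18 1-benzoyloxy-6-[(tert-butyldimethylsilyloxy)methyl]-2-hydroxy-5,6-(isopropylidenedioxy)cyclohexan-4-one (target numbering; O1/O5/O6 all cis; C2 epimers), via mercurio keto aldehyde 17 (not isolated)
Conditions: Hg(OCOCF3)2 (10 mol %), acetone/H2O 2:1, rt
Reagents that add atoms: water, O
Why: Divalent mercury adds to the terminal carbon of the electron-rich enol ether and water to sugar C5; the hemiketal collapses with loss of methanol to the open-chain intermediate 17, which carries the target's C4 ketone, a C3–Hg bond and the C2 aldehyde, and its mercury enolate adds to the aldehyde to form the C2–C3 bond before protonolysis returns the mercury salt. The closest known reaction is the Ferrier carbocyclization of 6-deoxyhex-5-enopyranosides to 2-deoxyinososes, which is known to run with catalytic Hg(OCOCF3)2 in aqueous acetone. The one ring that closes is the cyclohexanone, by a 6-(enolendo)-exo-trig aldol, while the pyranose ring is lost. The only new stereocenter is the C2 carbinol, governed by the chair-like aldol transition state but irrelevant because C2 becomes sp2 in step 13; C1, C5 and C6 are not touched. The step needs chemoselectivity only: hydration of the enol ether without hydrolysis of the dioxolane or the silyl ether, which the catalytic amount of mercury salt at room temperature (little free acid) and the enol ether being the only strongly nucleophilic π bond of 16 should secure.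

**Step 13**
Reactants: 18 1-benzoyloxy-6-[(tert-butyldimethylsilyloxy)methyl]-2-hydroxy-5,6-(isopropylidenedioxy)cyclohexan-4-one
Product: 20 1-benzoyloxy-6-[(tert-butyldimethylsilyloxy)methyl]-5,6-(isopropylidenedioxy)cyclohex-2-en-4-one (target numbering; O1/O5/O6 all cis), via mesylate 19 (not isolated)
Conditions: MsCl, Et3N, CH2Cl2, 0 °C to rt
Reagents that add atoms: none
Why: Mesylation of the β-hydroxy ketone followed by E1cB elimination through the C3 enolate gives the conjugated enone from either C2 epimer, and C5 should not epimerise because the cis fusion of the dioxolane is the stable one.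

**Step 14**
Reactants: 20 1-benzoyloxy-6-[(tert-butyldimethylsilyloxy)methyl]-5,6-(isopropylidenedioxy)cyclohex-2-en-4-one
Product: 21 1-benzoyloxy-6-[(tert-butyldimethylsilyloxy)methyl]-4-hydroxy-5,6-(isopropylidenedioxy)cyclohex-2-ene (O1/O4/O5/O6 all cis)
Conditions: NaBH4, CeCl3·7H2O, MeOH, −78 °C
Reagents that add atoms: none
Why: Luche reduction: the cerium-activated carbonyl undergoes clean 1,2-addition, and hydride should arrive on the convex face of the cis-fused bicycle, anti to the dioxolane C–O bond on the neighbouring C5, which places the new C4 hydroxyl cis to O5 (and so to O6 and O1) as the target requires.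

**Step 15**
Reactants: 21 1-benzoyloxy-6-[(tert-butyldimethylsilyloxy)methyl]-4-hydroxy-5,6-(isopropylidenedioxy)cyclohex-2-ene; 11 benzoyl chloride
Product: 22 1,4-bis(benzoyloxy)-6-[(tert-butyldimethylsilyloxy)methyl]-5,6-(isopropylidenedioxy)cyclohex-2-ene (all four ring oxygens cis)
Conditions: BzCl, pyridine, 4-(dimethylamino)pyridine (cat.), CH2Cl2, 0 °C
Reagents that add atoms: benzoyl chloride (compound 11), O=C(Cl)c1ccccc1
Why: Standard acylation (benzoyl chloride, pyridine, nucleophilic catalysis) of the only free hydroxyl, an allylic secondary alcohol, proceeds with retention at C4 because the C–O bond is not broken.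

**Step 16**
Reactants: 22 1,4-bis(benzoyloxy)-6-[(tert-butyldimethylsilyloxy)methyl]-5,6-(isopropylidenedioxy)cyclohex-2-ene
Product: 23 (1S,4R,5R,6R)-4-(benzoyloxy)-5,6-dihydroxy-6-(hydroxymethyl)cyclohex-2-en-1-yl benzoate (CNP0212417.4)
Conditions: CF3CO2H/H2O 4:1, 0 °C to rt
Reagents that add atoms: none
Why: Acid-catalysed hydrolysis cleaves the isopropylidene ketal and the primary TBS ether in one operation, whereas benzoates are stable to aqueous acid and acid-mediated acyl migration is slow at or below room temperature, so the C5, C6 and C7 hydroxyls should be freed with both esters in place.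

**Compound list**

1 | methyl 4,6-O-benzylidene-α-D-glucopyranoside ((R)-benzylidene; commercial) | CO[C@H]1O[C@@H]2CO[C@@H](c3ccccc3)O[C@H]2[C@H](O)[C@H]1O | starting material
2 | methyl 4,6-O-benzylidene-2,3-O-(dibutylstannylene)-α-D-glucopyranoside | CO[C@H]1O[C@@H]2CO[C@@H](c3ccccc3)O[C@H]2[C@@H]3O[Sn](CCCC)(CCCC)O[C@@H]13 | intermediate
3 | methyl 4,6-O-benzylidene-2-O-(4-methoxybenzyl)-α-D-glucopyranoside | CO[C@H]1O[C@@H]2CO[C@@H](c3ccccc3)O[C@H]2[C@H](O)[C@H]1OCc1ccc(OC)cc1 | intermediate
4 | methyl 4,6-O-benzylidene-2-O-(4-methoxybenzyl)-α-D-ribo-hexopyranosid-3-ulose | CO[C@H]1O[C@@H]2CO[C@@H](c3ccccc3)O[C@H]2C(=O)[C@H]1OCc1ccc(OC)cc1 | intermediate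
5 | (chloromethyl)(isopropoxy)dimethylsilane | CC(C)O[Si](C)(C)CCl | starting material
6 | [(isopropoxydimethylsilyl)methyl]magnesium chloride | CC(C)O[Si](C)(C)C[Mg]Cl | intermediate
7 | methyl 4,6-O-benzylidene-3-C-[(isopropoxydimethylsilyl)methyl]-2-O-(4-methoxybenzyl)-α-D-allopyranoside | CO[C@H]1O[C@@H]2CO[C@@H](c3ccccc3)O[C@H]2[C@](O)(C[Si](C)(C)OC(C)C)[C@H]1OCc1ccc(OC)cc1 | intermediate
8 | methyl 4,6-O-benzylidene-3-C-(hydroxymethyl)-2-O-(4-methoxybenzyl)-α-D-allopyranoside | CO[C@H]1O[C@@H]2CO[C@@H](c3ccccc3)O[C@H]2[C@](O)(CO)[C@H]1OCc1ccc(OC)cc1 | intermediate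
9 | methyl 4,6-O-benzylidene-3-C-[(tert-butyldimethylsilyloxy)methyl]-2-O-(4-methoxybenzyl)-α-D-allopyranoside | CO[C@H]1O[C@@H]2CO[C@@H](c3ccccc3)O[C@H]2[C@](O)(CO[Si](C)(C)C(C)(C)C)[C@H]1OCc1ccc(OC)cc1 | intermediate
10 | methyl 4,6-O-benzylidene-3-C-[(tert-butyldimethylsilyloxy)methyl]-α-D-allopyranoside | CO[C@H]1O[C@@H]2CO[C@@H](c3ccccc3)O[C@H]2[C@](O)(CO[Si](C)(C)C(C)(C)C)[C@H]1O | intermediate
11 | benzoyl chloride | O=C(Cl)c1ccccc1 | starting material
12 | methyl 2-O-benzoyl-4,6-O-benzylidene-3-C-[(tert-butyldimethylsilyloxy)methyl]-α-D-allopyranoside | CO[C@H]1O[C@@H]2CO[C@@H](c3ccccc3)O[C@H]2[C@](O)(CO[Si](C)(C)C(C)(C)C)[C@H]1OC(=O)c1ccccc1 | intermediate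
13 | methyl 2-O-benzoyl-3-C-[(tert-butyldimethylsilyloxy)methyl]-α-D-allopyranoside | CO[C@H]1O[C@H](CO)[C@@H](O)[C@](O)(CO[Si](C)(C)C(C)(C)C)[C@H]1OC(=O)c1ccccc1 | intermediate
14 | methyl 2-O-benzoyl-3-C-[(tert-butyldimethylsilyloxy)methyl]-6-deoxy-6-iodo-α-D-allopyranoside | CO[C@H]1O[C@H](CI)[C@@H](O)[C@](O)(CO[Si](C)(C)C(C)(C)C)[C@H]1OC(=O)c1ccccc1 | intermediate
15 | methyl 2-O-benzoyl-3-C-[(tert-butyldimethylsilyloxy)methyl]-6-deoxy-6-iodo-3,4-O-isopropylidene-α-D-allopyranoside | CO[C@H]1O[C@H](CI)[C@H]2OC(C)(C)O[C@@]2(CO[Si](C)(C)C(C)(C)C)[C@H]1OC(=O)c1ccccc1 | intermediate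
16 | methyl 2-O-benzoyl-3-C-[(tert-butyldimethylsilyloxy)methyl]-6-deoxy-3,4-O-isopropylidene-α-D-ribo-hex-5-enopyranoside | CO[C@H]1OC(=C)[C@H]2OC(C)(C)O[C@@]2(CO[Si](C)(C)C(C)(C)C)[C@H]1OC(=O)c1ccccc1 | intermediate
17 | open-chain mercurio keto aldehyde: 2-O-benzoyl-3-C-[(tert-butyldimethylsilyloxy)methyl]-6-deoxy-3,4-O-isopropylidene-6-(trifluoroacetoxymercurio)-D-ribo-hexos-5-ulose | O=C[C@H](OC(=O)c1ccccc1)[C@]1(CO[Si](C)(C)C(C)(C)C)OC(C)(C)O[C@@H]1C(=O)C[Hg]OC(=O)C(F)(F)F | intermediate
18 | 1-benzoyloxy-6-[(tert-butyldimethylsilyloxy)methyl]-2-hydroxy-5,6-(isopropylidenedioxy)cyclohexan-4-one (target numbering; O1, O5, O6 cis; C2 either epimer) | O=C(O[C@H]1C(O)CC(=O)[C@H]2OC(C)(C)O[C@@]12CO[Si](C)(C)C(C)(C)C)c1ccccc1 | intermediate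
19 | 2-O-methanesulfonate of 18 | O=C(O[C@H]1C(OS(C)(=O)=O)CC(=O)[C@H]2OC(C)(C)O[C@@]12CO[Si](C)(C)C(C)(C)C)c1ccccc1 | intermediate
20 | 1-benzoyloxy-6-[(tert-butyldimethylsilyloxy)methyl]-5,6-(isopropylidenedioxy)cyclohex-2-en-4-one (O1, O5, O6 cis) | O=C(O[C@H]1C=CC(=O)[C@H]2OC(C)(C)O[C@@]12CO[Si](C)(C)C(C)(C)C)c1ccccc1 | intermediate
21 | 1-benzoyloxy-6-[(tert-butyldimethylsilyloxy)methyl]-4-hydroxy-5,6-(isopropylidenedioxy)cyclohex-2-ene (O1, O4, O5, O6 cis) | O=C(O[C@H]1C=C[C@@H](O)[C@H]2OC(C)(C)O[C@@]12CO[Si](C)(C)C(C)(C)C)c1ccccc1 | intermediate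
22 | 1,4-bis(benzoyloxy)-6-[(tert-butyldimethylsilyloxy)methyl]-5,6-(isopropylidenedioxy)cyclohex-2-ene (all ring oxygens cis) | O=C(O[C@H]1C=C[C@@H](OC(=O)c2ccccc2)[C@H]2OC(C)(C)O[C@@]12CO[Si](C)(C)C(C)(C)C)c1ccccc1 | intermediate
23 | (1S,4R,5R,6R)-4-(benzoyloxy)-5,6-dihydroxy-6-(hydroxymethyl)cyclohex-2-en-1-yl benzoate (CNP0212417.4) | O=C(O[C@H]1C=C[C@@H](OC(=O)c2ccccc2)[C@@H](O)[C@]1(O)CO)c1ccccc1 | target

**Step count**

Total: 16 steps. Longest linear sequence: 16 steps (1 to 23); 5 and 11 are used as purchased.

**Steps most likely to fail**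

Step 12 (key step). The trifluoroacetic acid released in the aqueous mercury medium may slowly hydrolyse the isopropylidene ketal or the silyl ether, or hydration of the enol ether may be slowed by the cis-fused dioxolane next to sugar C5. The fallback postpones the ketal. Setting out from iodo diol 14, elimination with DBU gives the enopyranoside with free 3- and 4-hydroxyls, methyl 2-O-benzoyl-3-C-[(tert-butyldimethylsilyloxy)methyl]-6-deoxy-α-D-ribo-hex-5-enopyranoside F2. The same Hg(OCOCF3)2-catalysed carbocyclization, which tolerates free hydroxyls, gives the trihydroxy cyclohexanone F3. Ketalisation of its cis C5/C6 diol with 2,2-dimethoxypropane and pyridinium p-toluenesulfonate in acetone comes back to the route at 18.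

Step 14. Facial selectivity may be poor: the C7 branch lies on the face opposite to the dioxolane and can shield the wanted approach, so that hydride is delivered syn to the dioxolane. The fallback accepts that preference and inverts afterwards. From enone 20 the reduction is run to the C4-epimeric allylic alcohol F4 (with a bulkier hydride if that raises the bias). F4 is then esterified with benzoic acid under Mitsunobu conditions (PPh3, diisopropyl azodicarboxylate, THF, 0 °C); SN2 inversion at C4 gives dibenzoate 22 directly, in place of steps 14 and 15.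

Step 3. The Grignard reagent may enolise the doubly α-oxygenated ketone (recovered or C2-epimerised ketone), or equatorial attack may be incomplete, giving a mixture at the new quaternary center. The fallback uses methylene transfer instead of carbanion addition. From ketone 4, dimethylsulfoxonium methylide (Me3S(O)I, NaH, DMSO, rt) adds reversibly and should close to the spiro-epoxide with the CH2 equatorial and O3 axial, methyl 3,3'-anhydro-4,6-O-benzylidene-3-C-(hydroxymethyl)-2-O-(4-methoxybenzyl)-α-D-allopyranoside F1. Hydroxide opening at the unhindered epoxide CH2 (KOH, DMSO/H2O, 80 °C) gives diol 8, where the route is rejoined.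

**Further compounds**

F1 | step 3 | methyl 3,3'-anhydro-4,6-O-benzylidene-3-C-(hydroxymethyl)-2-O-(4-methoxybenzyl)-α-D-allopyranoside (spiro-epoxide) | CO[C@H]1O[C@@H]2CO[C@@H](c3ccccc3)O[C@H]2[C@]3(CO3)[C@H]1OCc1ccc(OC)cc1
F2 | step 12 | methyl 2-O-benzoyl-3-C-[(tert-butyldimethylsilyloxy)methyl]-6-deoxy-α-D-ribo-hex-5-enopyranoside | CO[C@H]1OC(=C)[C@@H](O)[C@](O)(CO[Si](C)(C)C(C)(C)C)[C@H]1OC(=O)c1ccccc1
F3 | step 12 | 1-benzoyloxy-6-[(tert-butyldimethylsilyloxy)methyl]-2,5,6-trihydroxycyclohexan-4-one (target numbering; O1, O5, O6 cis; C2 either epimer) | O=C(O[C@H]1C(O)CC(=O)[C@@H](O)[C@]1(O)CO[Si](C)(C)C(C)(C)C)c1ccccc1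
F4 | step 14 | C4 epimer of 21 (4-hydroxyl trans to O5) | O=C(O[C@H]1C=C[C@H](O)[C@H]2OC(C)(C)O[C@@]12CO[Si](C)(C)C(C)(C)C)c1ccccc1
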